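Ring A is joined to ring B only through the adjacent carbons C4a and C8a, and the C8 methoxy group sits next to C8a, so ring A is taken off as 3,4,5-trimethoxybenzyne. What remains, C1–C2–C3–C4, is a butadiene carrying the dimethoxyphenyl group on C1, an acyl camphorsultam on C2 and a silyloxymethyl group on C3. One aryne [4+2] cycloaddition forms C1–C8a and C4–C4a, closes ring B and sets C1. The C2=C3 alkene is then moved to C3=C4 through the C4 dienolate, C2 is brought to the trans configuration by equilibration, and hydride cleavage of the auxiliary and desilylation complete the diol.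

Key step: step 8

Assumption: the (3aS,6R,7aR)-sultam is taken to steer the aryne to the C1 face that gives 1R; if the induction runs the other way, the commercial (3aR,6S,7aS)-antipode would be used with no other change.

Locants C1–C8a are those of the naphthalene core of the target (aryl on C1, methoxy groups on C6–C8). TIPS = tri(propan-2-yl)silyl.

Step 1
Reactants: 1 3,4,5-trimethoxyphenol
Product: 2 2-bromo-3,4,5-trimethoxyphenol
Conditions: NBS (1.0 equiv), CH2Cl2, −78 °C to 0 °C
Reagents that add atoms: N-bromosuccinimide, O=C1CCC(=O)N1Br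
Why: Electrophilic aromatic bromination; the two open ring positions are equivalent and each is ortho to OH and para to a methoxy group, so one equivalent of NBS at low temperature should stop at the monobromide.

Step 2
Reactants: 2 2-bromo-3,4,5-trimethoxyphenol
Product: 6 3,4,5-trimethoxy-2-(trimethylsilyl)phenyl trifluoromethanesulfonate, via aryl trimethylsilyl ether 3 (not isolated), via aryllithium 4 (not isolated), via lithium silylphenoxide 5 (not isolated)
Conditions: (Me3Si)2NH, THF, reflux, then evaporate; n-BuLi, THF, −100 °C to −80 °C; Tf2O, −100 °C to rt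
Reagents that add atoms: hexamethyldisilazane, C[Si](C)(C)N[Si](C)(C)C; trifluoromethanesulfonic anhydride, O=S(=O)(OS(=O)(=O)C(F)(F)F)C(F)(F)F
Why: O-silylation, bromine–lithium exchange and retro-Brook (1,3 O-to-C) silyl migration place Me3Si on C2, and the phenoxide left behind is triflated, which is the standard sequence to ortho-silylaryl triflates.

Step 3
Reactants: 7 4-ethynyl-1,2-dimethoxybenzene
Product: 9 3-(3,4-dimethoxyphenyl)prop-2-ynoic acid, via lithium acetylide 8 (not isolated)
Conditions: n-BuLi, THF, −78 °C; CO2 (gas), −78 °C to rt; aq. HCl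
Reagents that add atoms: carbon dioxide, O=C=O
Why: Deprotonation of the terminal alkyne and carboxylation of the acetylide with CO2.

Step 4
Reactants: 9 3-(3,4-dimethoxyphenyl)prop-2-ynoic acid; 10 (3aS,6R,7aR)-2,10-camphorsultam
Product: 13 N-[3-(3,4-dimethoxyphenyl)prop-2-ynoyl]-(3aS,6R,7aR)-2,10-camphorsultam, via acid chloride 11 (not isolated), via sodium sultam salt 12 (not isolated)
Conditions: 9, (COCl)2, DMF (cat.), CH2Cl2, 0 °C to rt, evaporate; 10, NaH, toluene, 0 °C, then the acid chloride, 0 °C to rt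
Reagents that add atoms: none
Why: N-acylation of the sodium salt of the sultam by an acid chloride (nucleophilic acyl substitution), the usual entry to N-acyl camphorsultams.

Step 5
Reactants: 13 N-[3-(3,4-dimethoxyphenyl)prop-2-ynoyl]-(3aS,6R,7aR)-2,10-camphorsultam
Product: 14 N-[(2E)-3-(3,4-dimethoxyphenyl)-2-(tributylstannyl)prop-2-enoyl]-(3aS,6R,7aR)-2,10-camphorsultam
Conditions: Bu3SnH, Pd(PPh3)4 (cat.), THF, 0 °C to rt
Reagents that add atoms: tributyltin hydride, CCCC[SnH](CCCC)CCCC
Why: Palladium-catalysed hydrostannation of an alkynoyl compound adds Sn–H syn with tin on the carbon next to the carbonyl, so H and Sn are cis and the aryl group ends up cis to the carbonyl.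

Step 6
Reactants: 15 2-bromoprop-2-en-1-ol
Product: 16 [(2-bromoprop-2-en-1-yl)oxy]tri(propan-2-yl)silane
Conditions: i-Pr3SiCl, imidazole, DMF, rt
Reagents that add atoms: chlorotri(propan-2-yl)silane, CC(C)[Si](Cl)(C(C)C)C(C)C
Why: Silyl ether formation; the TIPS group is chosen because it should withstand CsF in steps 7 and 8 and the bases of steps 9 and 10, yet leave with Bu4NF at the end.

Step 7
Reactants: 14 N-[(2E)-3-(3,4-dimethoxyphenyl)-2-(tributylstannyl)prop-2-enoyl]-(3aS,6R,7aR)-2,10-camphorsultam; 16 [(2-bromoprop-2-en-1-yl)oxy]tri(propan-2-yl)silane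
Product: 17 N-[(2Z)-2-(3,4-dimethoxybenzylidene)-3-(TIPS-oxymethyl)but-3-enoyl]-(3aS,6R,7aR)-2,10-camphorsultam (aryl cis to the carbonyl)
Conditions: Pd(PPh3)4 (cat.), CuI (cat.), CsF, DMF, 45 °C
Reagents that add atoms: none
Why: Stille coupling, which keeps the alkene geometry of the stannane so that the aryl group points away from the new vinylidene unit; CuI and CsF speed transmetalation of the hindered alpha-stannyl enoyl unit.

Step 8
Reactants: 17 N-[(2Z)-2-(3,4-dimethoxybenzylidene)-3-(TIPS-oxymethyl)but-3-enoyl]-(3aS,6R,7aR)-2,10-camphorsultam; 6 3,4,5-trimethoxy-2-(trimethylsilyl)phenyl trifluoromethanesulfonate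
Product: 19 N-{[(1R)-1-(3,4-dimethoxyphenyl)-6,7,8-trimethoxy-3-(TIPS-oxymethyl)-1,4-dihydronaphthalen-2-yl]carbonyl}-(3aS,6R,7aR)-2,10-camphorsultam, via 3,4,5-trimethoxybenzyne 18 (not isolated)
Conditions: CsF (4 equiv), MeCN, rt, 6 (2 equiv) added slowly
Reagents that add atoms: none
Why: Fluoride attacks silicon of 6 and 1,2-loss of triflate releases aryne 18, which adds suprafacially across C1 and C4 of the s-cis diene in a concerted but asynchronous Diels–Alder reaction, the C4–C4a bond running ahead of the C1–C8a bond. The closest known reaction type is the [4+2] cycloaddition of arynes with acyclic N-dienoyl camphorsultams to give enantioenriched 1,4-dihydronaphthalenes; here the auxiliary sits on the internal C2 carbonyl, so the sense and level of its induction still have to be established. Ring B closes by intermolecular [4+2] annulation, two sigma bonds in one step, and not by an exo or endo cyclisation. The only new stereocentre, C1, is controlled by the sultam: the cis aryl group on C1 and the C3 substituent force the C2 carbonyl out of the diene plane, so the bornane unit covers one face of C1–C2 and the aryne should enter from the other (1R assumed). The step needs regioselectivity, which rests on the distortion of the aryne by the methoxy group next to the triple bond: the carbon remote from it (future C4a) is the electrophilic one and pairs with the unsubstituted, more nucleophilic CH2 terminus C4, leaving the aryl-bearing C1 to bond to C8a. Cycloaddition should win over ene reaction because the aryl group points outward and the 2,3-disubstitution favours the s-cis conformer, and the TIPS ether should survive the fluoride.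

Step 9
Reactants: 19 N-{[(1R)-1-(3,4-dimethoxyphenyl)-6,7,8-trimethoxy-3-(TIPS-oxymethyl)-1,4-dihydronaphthalen-2-yl]carbonyl}-(3aS,6R,7aR)-2,10-camphorsultam
Product: 21 N-{[(1R,2R)-1-(3,4-dimethoxyphenyl)-6,7,8-trimethoxy-3-(TIPS-oxymethyl)-1,2-dihydronaphthalen-2-yl]carbonyl}-(3aS,6R,7aR)-2,10-camphorsultam (1,2-cis; obtained as a C2 epimer mixture expected to be rich in this isomer), via lithium dienolate 20 (not isolated)
Conditions: LiN(SiMe3)2, THF, −78 °C; AcOH, −78 °C
Reagents that add atoms: none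
Why: Deconjugative protonation of an extended enolate: the base removes a C4 hydrogen (benzylic and vinylogous to the imide carbonyl, far more acidic than C1–H) and kinetic protonation of the dienolate occurs at the alpha carbon C2, which moves the alkene to C3=C4; since the proton should arrive on the face opposite the pseudoaxial C1 aryl group, the acyl group is expected to end up cis to the aryl group, and C2 is therefore corrected in step 10.

Step 10
Reactants: 21 N-{[(1R,2R)-1-(3,4-dimethoxyphenyl)-6,7,8-trimethoxy-3-(TIPS-oxymethyl)-1,2-dihydronaphthalen-2-yl]carbonyl}-(3aS,6R,7aR)-2,10-camphorsultam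
Product: 22 N-{[(1R,2S)-1-(3,4-dimethoxyphenyl)-6,7,8-trimethoxy-3-(TIPS-oxymethyl)-1,2-dihydronaphthalen-2-yl]carbonyl}-(3aS,6R,7aR)-2,10-camphorsultam (1,2-trans)
Conditions: DBU (0.3 equiv), toluene, rt
Reagents that add atoms: none
Why: Base-mediated epimerisation through the same dienolate: reprotonation at the alpha carbon is faster than at C4, so the two C2 epimers interconvert without the alkene moving back, and the 1,2-trans isomer (aryl and acyl both pseudoaxial, free of the gauche and allylic strain of the cis isomer) should accumulate, which sets C2 as S under thermodynamic control.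

Step 11
Reactants: 22 N-{[(1R,2S)-1-(3,4-dimethoxyphenyl)-6,7,8-trimethoxy-3-(TIPS-oxymethyl)-1,2-dihydronaphthalen-2-yl]carbonyl}-(3aS,6R,7aR)-2,10-camphorsultam
Product: 23 [(1R,2S)-1-(3,4-dimethoxyphenyl)-6,7,8-trimethoxy-3-(TIPS-oxymethyl)-1,2-dihydronaphthalen-2-yl]methanol
Conditions: LiAlH4, THF, 0 °C; aq. potassium sodium tartrate
Reagents that add atoms: none
Why: Reductive cleavage of the N-acyl sultam by LiAlH4 gives the primary alcohol and returns the auxiliary, and the silyl ether, the styrene-type alkene and both stereocentres should be untouched.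

Step 12
Reactants: 23 [(1R,2S)-1-(3,4-dimethoxyphenyl)-6,7,8-trimethoxy-3-(TIPS-oxymethyl)-1,2-dihydronaphthalen-2-yl]methanol
Product: 24 [(1R,2S)-1-(3,4-dimethoxyphenyl)-6,7,8-trimethoxy-1,2-dihydronaphthalene-2,3-diyl]dimethanol
Conditions: Bu4NF, THF, 0 °C to rt
Reagents that add atoms: none
Why: Fluoride-induced cleavage of the silyl ether frees the second primary alcohol under non-acidic conditions that spare the allylic and benzylic positions.

Compound list
1 | 3,4,5-trimethoxyphenol | COc1cc(O)cc(OC)c1OC | starting material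
2 | 2-bromo-3,4,5-trimethoxyphenol | COc1cc(O)c(Br)c(OC)c1OC | intermediate
3 | (2-bromo-3,4,5-trimethoxyphenoxy)trimethylsilane (not isolated) | COc1cc(O[Si](C)(C)C)c(Br)c(OC)c1OC | intermediate
4 | [2,3,4-trimethoxy-6-(trimethylsilyloxy)phenyl]lithium (not isolated) | COc1cc(O[Si](C)(C)C)c([Li])c(OC)c1OC | intermediate
5 | lithium 3,4,5-trimethoxy-2-(trimethylsilyl)phenoxide (not isolated) | COc1cc([O-])c([Si](C)(C)C)c(OC)c1OC.[Li+] | intermediate
6 | 3,4,5-trimethoxy-2-(trimethylsilyl)phenyl trifluoromethanesulfonate | COc1cc(OS(=O)(=O)C(F)(F)F)c([Si](C)(C)C)c(OC)c1OC | intermediate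
7 | 4-ethynyl-1,2-dimethoxybenzene | COc1ccc(C#C)cc1OC | starting material
8 | lithium (3,4-dimethoxyphenyl)acetylide (not isolated) | COc1ccc(C#C[Li])cc1OC | intermediate
9 | 3-(3,4-dimethoxyphenyl)prop-2-ynoic acid | COc1ccc(C#CC(=O)O)cc1OC | intermediate
10 | (3aS,6R,7aR)-2,10-camphorsultam, the (−)-enantiomer | CC1(C)[C@@H]2CC[C@]13CS(=O)(=O)N[C@@H]3C2 | starting material
11 | 3-(3,4-dimethoxyphenyl)prop-2-ynoyl chloride (not isolated) | COc1ccc(C#CC(Cl)=O)cc1OC | intermediate
12 | sodium salt of (3aS,6R,7aR)-2,10-camphorsultam (not isolated) | CC1(C)[C@@H]2CC[C@]13CS(=O)(=O)[N-][C@@H]3C2.[Na+] | intermediate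
13 | N-[3-(3,4-dimethoxyphenyl)prop-2-ynoyl]-(3aS,6R,7aR)-2,10-camphorsultam | CC1(C)[C@@H]2CC[C@]13CS(=O)(=O)N(C(=O)C#Cc4ccc(OC)c(OC)c4)[C@@H]3C2 | intermediate
14 | N-[(2E)-3-(3,4-dimethoxyphenyl)-2-(tributylstannyl)prop-2-enoyl]-(3aS,6R,7aR)-2,10-camphorsultam | CC1(C)[C@@H]2CC[C@]13CS(=O)(=O)N(C(=O)/C(=C\c4ccc(OC)c(OC)c4)[Sn](CCCC)(CCCC)CCCC)[C@@H]3C2 | intermediate
15 | 2-bromoprop-2-en-1-ol | OCC(Br)=C | starting material
16 | [(2-bromoprop-2-en-1-yl)oxy]tri(propan-2-yl)silane | C=C(Br)CO[Si](C(C)C)(C(C)C)C(C)C | intermediate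
17 | N-[(2Z)-2-(3,4-dimethoxybenzylidene)-3-(TIPS-oxymethyl)but-3-enoyl]-(3aS,6R,7aR)-2,10-camphorsultam, aryl cis to the carbonyl | CC1(C)[C@@H]2CC[C@]13CS(=O)(=O)N(C(=O)/C(=C\c4ccc(OC)c(OC)c4)C(=C)CO[Si](C(C)C)(C(C)C)C(C)C)[C@@H]3C2 | intermediate
18 | 3,4,5-trimethoxybenzyne (not isolated) | COC1=CC#CC(OC)=C1OC | intermediate
19 | N-{[(1R)-1-(3,4-dimethoxyphenyl)-6,7,8-trimethoxy-3-(TIPS-oxymethyl)-1,4-dihydronaphthalen-2-yl]carbonyl}-(3aS,6R,7aR)-2,10-camphorsultam | CC1(C)[C@@H]2CC[C@]13CS(=O)(=O)N(C(=O)C4=C(CO[Si](C(C)C)(C(C)C)C(C)C)Cc5cc(OC)c(OC)c(OC)c5[C@H]4c6ccc(OC)c(OC)c6)[C@@H]3C2 | intermediate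
20 | lithium dienolate of 19, C2=C(OLi)N exocyclic and C3=C4 in the ring (not isolated) | CC1(C)[C@@H]2CC[C@]13CS(=O)(=O)N(C(O[Li])=C4C(CO[Si](C(C)C)(C(C)C)C(C)C)=Cc5cc(OC)c(OC)c(OC)c5[C@H]4c6ccc(OC)c(OC)c6)[C@@H]3C2 | intermediate
21 | N-{[(1R,2R)-1-(3,4-dimethoxyphenyl)-6,7,8-trimethoxy-3-(TIPS-oxymethyl)-1,2-dihydronaphthalen-2-yl]carbonyl}-(3aS,6R,7aR)-2,10-camphorsultam, 1,2-cis | CC1(C)[C@@H]2CC[C@]13CS(=O)(=O)N(C(=O)[C@H]4C(CO[Si](C(C)C)(C(C)C)C(C)C)=Cc5cc(OC)c(OC)c(OC)c5[C@H]4c6ccc(OC)c(OC)c6)[C@@H]3C2 | intermediate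
22 | N-{[(1R,2S)-1-(3,4-dimethoxyphenyl)-6,7,8-trimethoxy-3-(TIPS-oxymethyl)-1,2-dihydronaphthalen-2-yl]carbonyl}-(3aS,6R,7aR)-2,10-camphorsultam, 1,2-trans | CC1(C)[C@@H]2CC[C@]13CS(=O)(=O)N(C(=O)[C@@H]4C(CO[Si](C(C)C)(C(C)C)C(C)C)=Cc5cc(OC)c(OC)c(OC)c5[C@H]4c6ccc(OC)c(OC)c6)[C@@H]3C2 | intermediate
23 | [(1R,2S)-1-(3,4-dimethoxyphenyl)-6,7,8-trimethoxy-3-(TIPS-oxymethyl)-1,2-dihydronaphthalen-2-yl]methanol | COc1ccc([C@@H]2c3c(cc(OC)c(OC)c3OC)C=C(CO[Si](C(C)C)(C(C)C)C(C)C)[C@H]2CO)cc1OC | intermediate
24 | [(1R,2S)-1-(3,4-dimethoxyphenyl)-6,7,8-trimethoxy-1,2-dihydronaphthalene-2,3-diyl]dimethanol, 1,2-trans | COc1ccc([C@@H]2c3c(cc(OC)c(OC)c3OC)C=C(CO)[C@H]2CO)cc1OC | target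

Total step count: 12.
Longest linear sequence: 9 steps (3, 4, 5, 7, 8, 9, 10, 11, 12).

Steps most likely to fail

Step 8. The sultam on the internal C2 carbonyl may discriminate the two diene faces only weakly, so that both C1 epimers form; part of the aryne may also be lost to ene reaction at the allylic OCH2 group. The fallback changes how the absolute configuration is secured, from induction to covalent resolution. It sets out from 17: the cycloaddition is run as before without relying on the auxiliary for face selection, and 19 is separated from its C1 epimer, the (1S) adduct F1, by crystallisation or chromatography, the two being diastereomers because of the bound sultam. It returns to the route at 19.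

Step 9. The crowded, fully substituted imide may not flatten enough for clean removal of a C4 hydrogen, the OCH2 hydrogens may be removed instead, or the anion may be reprotonated at C4 and return 19. The fallback replaces the strong-base imide dienolate by soft enolisation of an aldehyde. It sets out from 19: LiAlH4 cleaves the auxiliary to give the allylic alcohol F2, oxidation with the periodinane DMP gives the enal F3, and Et3SiOTf with Et3N removes a C4 hydrogen to give the triethylsilyl dienol ether F4, in which the ring alkene already lies at C3=C4. K2CO3 in MeOH then cleaves the enol ether and lets the aldehyde settle as the trans aldehyde F5, and NaBH4 added to the same flask reduces it to 23, where the fallback rejoins the route.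

Step 10. Protonation of the dienolate at C4 may compete with protonation at C2, so that material slides back to the conjugated isomer 19, or deprotonation of the hindered imide at C2 may be too slow. The fallback moves the equilibration to the ester level after removal of the auxiliary. It sets out from 21: NaOMe in MeOH/THF exchanges the sultam for methoxide and equilibrates C2 in a protic medium, where reprotonation at the alpha carbon dominates, to give the trans methyl ester F6. LiAlH4 reduction of F6 gives 23, where the fallback rejoins the route.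

Further compounds
F1 | step 8 | N-{[(1S)-1-(3,4-dimethoxyphenyl)-6,7,8-trimethoxy-3-(TIPS-oxymethyl)-1,4-dihydronaphthalen-2-yl]carbonyl}-(3aS,6R,7aR)-2,10-camphorsultam, C1 epimer of 19 | CC1(C)[C@@H]2CC[C@]13CS(=O)(=O)N(C(=O)C4=C(CO[Si](C(C)C)(C(C)C)C(C)C)Cc5cc(OC)c(OC)c(OC)c5[C@@H]4c6ccc(OC)c(OC)c6)[C@@H]3C2
F2 | step 9 | [(1S)-1-(3,4-dimethoxyphenyl)-6,7,8-trimethoxy-3-(TIPS-oxymethyl)-1,4-dihydronaphthalen-2-yl]methanol, C1 arranged in space as in 19 | OCC1=C(CO[Si](C(C)C)(C(C)C)C(C)C)Cc2cc(OC)c(OC)c(OC)c2[C@H]1c3ccc(OC)c(OC)c3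
F3 | step 9 | (1R)-1-(3,4-dimethoxyphenyl)-6,7,8-trimethoxy-3-(TIPS-oxymethyl)-1,4-dihydronaphthalene-2-carbaldehyde | O=CC1=C(CO[Si](C(C)C)(C(C)C)C(C)C)Cc2cc(OC)c(OC)c(OC)c2[C@H]1c3ccc(OC)c(OC)c3
F4 | step 9 | {[(1S)-1-(3,4-dimethoxyphenyl)-6,7,8-trimethoxy-3-(TIPS-oxymethyl)naphthalen-2(1H)-ylidene]methoxy}triethylsilane | CC[Si](CC)(CC)OC=C1C(CO[Si](C(C)C)(C(C)C)C(C)C)=Cc2cc(OC)c(OC)c(OC)c2[C@H]1c3ccc(OC)c(OC)c3
F5 | step 9 | (1R,2S)-1-(3,4-dimethoxyphenyl)-6,7,8-trimethoxy-3-(TIPS-oxymethyl)-1,2-dihydronaphthalene-2-carbaldehyde | O=C[C@@H]1C(CO[Si](C(C)C)(C(C)C)C(C)C)=Cc2cc(OC)c(OC)c(OC)c2[C@H]1c3ccc(OC)c(OC)c3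
F6 | step 10 | methyl (1R,2S)-1-(3,4-dimethoxyphenyl)-6,7,8-trimethoxy-3-(TIPS-oxymethyl)-1,2-dihydronaphthalene-2-carboxylate | COC(=O)[C@@H]1C(CO[Si](C(C)C)(C(C)C)C(C)C)=Cc2cc(OC)c(OC)c(OC)c2[C@H]1c3ccc(OC)c(OC)c3
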